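**Retrosynthetic overview**
1. Ring numbering used below: C1 = ester carbinol (S), C2=C3(Me) E-olefin, C4, C5, C6–C7(Me) oxirane (R,R), C8–C10, C11 = CMe2. The target is an eleven-membered carbocycle fused to an oxirane.
2. Oxirane (last ring formed): catalyst-controlled Shi epoxidation of the C6=C7 olefin of the (1S,2E,6E)-cycloundecadienyl 4-methoxybenzoate.
3. Eleven-membered ring (first ring formed): the C5–C6 bond, closed by one-pot diene hydroboration and intramolecular B-alkyl Suzuki–Miyaura coupling of an acyclic trienyl iodide. The enabling feature is that oxirane carbon C6 is, one oxidation level down, the CH end of an E-trisubstituted C6=C7 olefin and can carry iodine, while C5 is the terminus of a conjugated C2=C3–C4=C5 diene that 9-BBN borylates only at C5.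
4. Acyclic precursor: C1–C2 bond and the C1 stereocentre from catalytic asymmetric addition of a dienylzinc (C2–C5) to a neopentyl aldehyde (C1, C6–C11), then acylation with the anisoyl unit.
5. Both E-trisubstituted olefins come from Negishi carboalumination of pent-4-yn-1-ol and prop-2-yn-1-ol; the quaternary C11 from alkylation of isobutyronitrile.

Key step: step 10

Remark on the chemistry: the target is read as the (1S,2E,6R,7R) isomer with a trans-oxirane; the facial sense of (−)-MIB (Si-face attack) and of the D-fructose-derived Shi ketone ((R,R)-epoxide from an E-trisubstituted olefin) is assigned by analogy with simple substrates, and the enantiomeric ligand or ketone would be used if the opposite sense were found.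

**Step 1**
Reactants: 1 pent-4-yn-1-ol
Product: 3 (E)-5-iodo-4-methylpent-4-en-1-ol, via alkenylalane 2 (not isolated)
Conditions: AlMe3 (3 equiv), Cp2ZrCl2 (0.2 equiv), CH2Cl2, 0 °C to rt; then I2, THF, −30 to 0 °C; aq. K2CO3
Reagents that add atoms: trimethylaluminium, C[Al](C)C; iodine, [I][I]
Why: Zirconium-catalysed Negishi carboalumination adds methyl and aluminium syn across the terminal alkyne with aluminium at the terminal carbon, and iodinolysis with retention fixes the E geometry (iodine cis to methyl).

**Step 2**
Reactants: 3 (E)-5-iodo-4-methylpent-4-en-1-ol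
Product: 4 (E)-1,5-diiodo-2-methylpent-1-ene
Conditions: I2, PPh3, imidazole, CH2Cl2, 0 °C to rt
Reagents that add atoms: iodine, [I][I]
Why: Appel-type iodination converts the primary alcohol into the iodide by SN2 displacement of the oxyphosphonium group and leaves the alkenyl iodide untouched.

**Step 3**
Reactants: 5 isobutyronitrile; 4 (E)-1,5-diiodo-2-methylpent-1-ene
Product: 7 (E)-7-iodo-2,2,6-trimethylhept-6-enenitrile, via lithiated isobutyronitrile 6 (not isolated)
Conditions: LiN(i-Pr)2 (LDA), THF, −78 °C; then 4, −78 °C to rt
Reagents that add atoms: none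
Why: SN2 alkylation of the lithiated nitrile by the primary alkyl iodide builds the gem-dimethyl quaternary carbon C11, the sp2 C–I bond being inert to the nucleophile.

**Step 4**
Reactants: 7 (E)-7-iodo-2,2,6-trimethylhept-6-enenitrile
Product: 9 (E)-7-iodo-2,2,6-trimethylhept-6-enal, via N-aluminio imine 8 (not isolated)
Conditions: i-Bu2AlH (DIBAL-H), CH2Cl2, −78 °C; then 1 M aq. HCl, 0 °C
Reagents that add atoms: water, O
Why: Nitrile half-reduction: DIBAL-H adds once to the hindered tertiary nitrile to give an aluminium imide that is stable at low temperature and is hydrolysed to the non-enolisable aldehyde.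

**Step 5**
Reactants: 10 prop-2-yn-1-ol
Product: 12 (E)-3-iodo-2-methylprop-2-en-1-ol, via alkenylalane 11 (not isolated)
Conditions: AlMe3 (3 equiv), Cp2ZrCl2 (0.25 equiv), CH2Cl2, 0 °C to rt; then I2, THF, −30 to 0 °C; aq. K2CO3
Reagents that add atoms: trimethylaluminium, C[Al](C)C; iodine, [I][I]
Why: Negishi carboalumination with syn delivery of methyl (internal carbon) and aluminium (terminal carbon), followed by stereoretentive iodinolysis, gives the E-alkenyl iodide with iodine trans to the hydroxymethyl group.

**Step 6**
Reactants: 12 (E)-3-iodo-2-methylprop-2-en-1-ol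
Product: 13 (E)-3-iodo-2-methylprop-2-enal
Conditions: MnO2 (activated, excess), CH2Cl2, rt
Reagents that add atoms: none
Why: Allylic oxidation with MnO2 is selective for the allylic alcohol under neutral conditions that preserve the alkenyl iodide and its geometry.

**Step 7**
Reactants: 13 (E)-3-iodo-2-methylprop-2-enal
Product: 14 (E)-1-iodo-2-methylbuta-1,3-diene
Conditions: Ph3PCH3Br, KOt-Bu, THF, 0 °C; then 13, 0 °C to rt; the volatile diene kept as a solution
Reagents that add atoms: methyltriphenylphosphonium bromide, C[P+](c1ccccc1)(c1ccccc1)c1ccccc1.[Br-]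
Why: Wittig methylenation of the enal with the unstabilised ylide installs the terminal vinyl group without disturbing the existing E-olefin.

**Step 8**
Reactants: 14 (E)-1-iodo-2-methylbuta-1,3-diene; 9 (E)-7-iodo-2,2,6-trimethylhept-6-enal
Product: 17 (3E,5S,10E)-11-iodo-3,6,6,10-tetramethylundeca-1,3,10-trien-5-ol, via dienyllithium 15 (not isolated), via butyl dienyl zinc 16 (not isolated)
Conditions: 14, t-BuLi (2 equiv), Et2O, −78 °C; ZnCl2, −78 to 0 °C; n-BuLi, −78 °C; N,N,N',N'-tetraethylethylenediamine, toluene; (−)-MIB (10 mol%), then 9, 0 °C; aq. NH4Cl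
Reagents that add atoms: none
Why: Iodine–lithium exchange with retention of olefin geometry, transmetalation to a mixed alkyl alkenyl zinc and amino-alcohol-catalysed enantioselective alkenylzinc 1,2-addition, in which the sp2 group transfers selectively, the zinc reagent does not exchange with the alkenyl iodide of 9, and the (−)-ligand is expected to direct attack to the Si face of the aldehyde, which corresponds to the (S)-carbinol at C1.

**Step 9**
Reactants: 17 (3E,5S,10E)-11-iodo-3,6,6,10-tetramethylundeca-1,3,10-trien-5-ol; 18 4-methoxybenzoyl chloride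
Product: 19 (3E,5S,10E)-11-iodo-3,6,6,10-tetramethylundeca-1,3,10-trien-5-yl 4-methoxybenzoate
Conditions: DMAP, Et3N, CH2Cl2, 0 to 40 °C
Reagents that add atoms: none
Why: DMAP-catalysed acylation through the acylpyridinium ion esterifies the hindered secondary alcohol with retention at C1, under basic conditions that avoid ionisation of the dienylic C–O bond.

**Step 10**
Reactants: 19 (3E,5S,10E)-11-iodo-3,6,6,10-tetramethylundeca-1,3,10-trien-5-yl 4-methoxybenzoate
Product: 21 (1S,2E,6E)-3,7,11,11-tetramethylcycloundeca-2,6-dien-1-yl 4-methoxybenzoate, via alkylborane 20 (not isolated)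
Conditions: 9-BBN dimer (0.6 equiv), THF, 0 °C to rt; then syringe-pump addition over 12 h to Pd(dppf)Cl2·CH2Cl2 (15 mol%), AsPh3 (30 mol%), Cs2CO3 (3 equiv), degassed DMF/THF/H2O, 45 °C, about 2 mM final concentration
Reagents that add atoms: none
Why: 9-BBN adds only to the terminal C4=C5 vinyl of the conjugated diene, with boron at C5, because the trisubstituted C2=C3 olefin and the iodinated C6=C7 olefin are too hindered for this bulky borane; zerovalent palladium then inserts into the C6–I bond with retention, the base-activated borate transfers the primary C5 alkyl group to the divalent alkenylpalladium centre, and reductive elimination forms the C5–C6 bond. The closest known reaction type is the intramolecular B-alkyl Suzuki–Miyaura macrocyclisation used to close carbocycles of twelve or more atoms, applied here one ring size lower. The eleven-membered carbocycle is closed in an endo sense by reductive elimination from a twelve-membered palladacycle in which both reacting carbons lie in the chain. No stereocentre is created: the S centre at C1 is remote and untouched, and both E-trisubstituted olefins arrive in place because oxidative addition, transmetalation and reductive elimination are stereoretentive. The step needs chemoselective anti-Markovnikov monohydroboration (secured by the steric gap between the vinyl terminus and the two trisubstituted olefins), ring closure in preference to oligomerisation (secured by slow addition at millimolar concentration and helped by the gem-dimethyl group and the two rigid E-olefins), and no ionisation of the allylic anisoate (this hindered trisubstituted allylic ester should react with zerovalent palladium far more slowly than the alkenyl iodide).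

**Step 11**
Reactants: 21 (1S,2E,6E)-3,7,11,11-tetramethylcycloundeca-2,6-dien-1-yl 4-methoxybenzoate
Product: 22 (1S,2E,6R,7R)-6,7-epoxy-3,7,11,11-tetramethylcycloundec-2-en-1-yl 4-methoxybenzoate
Conditions: D-fructose-derived Shi ketone (30 mol%), Oxone, K2CO3, Bu4NHSO4, MeCN/dimethoxymethane/aq. Na2B4O7–Na2EDTA buffer (pH 10.5), 0 °C
Reagents that add atoms: potassium peroxymonosulfate (active component of Oxone), [K+].[O-]S(=O)(=O)OO
Why: Shi asymmetric epoxidation, in which the chiral dioxirane transfers oxygen through a spiro transition state to one face of the E-trisubstituted C6=C7 olefin and should set both oxirane centres as (6R,7R) under catalyst control, while the C2=C3 olefin is deactivated by the allylic ester and shielded by the neopentyl carbon.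

**Compound list**
1 | pent-4-yn-1-ol | OCCCC#C | starting material
2 | (E)-[5-(dimethylaluminiooxy)-2-methylpent-1-en-1-yl]dimethylaluminium | C[Al](C)OCCC/C(C)=C/[Al](C)C | intermediate
3 | (E)-5-iodo-4-methylpent-4-en-1-ol | OCCC/C(C)=C/I | intermediate
4 | (E)-1,5-diiodo-2-methylpent-1-ene | ICCC/C(C)=C/I | intermediate
5 | isobutyronitrile (2-methylpropanenitrile) | CC(C)C#N | starting material
6 | lithiated isobutyronitrile (N-lithio dimethylketenimine) | CC(C)=C=N[Li] | intermediate
7 | (E)-7-iodo-2,2,6-trimethylhept-6-enenitrile | N#CC(C)(C)CCC/C(C)=C/I | intermediate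
8 | N-(diisobutylaluminio) imine of (E)-7-iodo-2,2,6-trimethylhept-6-enal | CC(C)C[Al](CC(C)C)N=CC(C)(C)CCC/C(C)=C/I | intermediate
9 | (E)-7-iodo-2,2,6-trimethylhept-6-enal | O=CC(C)(C)CCC/C(C)=C/I | intermediate
10 | prop-2-yn-1-ol | OCC#C | starting material
11 | (E)-[3-(dimethylaluminiooxy)-2-methylprop-1-en-1-yl]dimethylaluminium | C[Al](C)OC/C(C)=C/[Al](C)C | intermediate
12 | (E)-3-iodo-2-methylprop-2-en-1-ol | OC/C(C)=C/I | intermediate
13 | (E)-3-iodo-2-methylprop-2-enal | O=C/C(C)=C/I | intermediate
14 | (E)-1-iodo-2-methylbuta-1,3-diene | C=C/C(C)=C/I | intermediate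
15 | [(1E)-2-methylbuta-1,3-dien-1-yl]lithium | [Li]/C=C(C)/C=C | intermediate
16 | butyl[(1E)-2-methylbuta-1,3-dien-1-yl]zinc | CCCC[Zn]/C=C(C)/C=C | intermediate
17 | (3E,5S,10E)-11-iodo-3,6,6,10-tetramethylundeca-1,3,10-trien-5-ol | C=C/C(C)=C/[C@H](O)C(C)(C)CCC/C(C)=C/I | intermediate
18 | 4-methoxybenzoyl chloride | COc1ccc(cc1)C(Cl)=O | starting material
19 | (3E,5S,10E)-11-iodo-3,6,6,10-tetramethylundeca-1,3,10-trien-5-yl 4-methoxybenzoate | COc1ccc(cc1)C(=O)O[C@@H](/C=C(C)/C=C)C(C)(C)CCC/C(C)=C/I | intermediate
20 | (3E,5S,10E)-1-(9-borabicyclo[3.3.1]nonan-9-yl)-11-iodo-3,6,6,10-tetramethylundeca-3,10-dien-5-yl 4-methoxybenzoate | COc1ccc(cc1)C(=O)O[C@@H](/C=C(C)/CCB1C2CCCC1CCC2)C(C)(C)CCC/C(C)=C/I | intermediate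
21 | (1S,2E,6E)-3,7,11,11-tetramethylcycloundeca-2,6-dien-1-yl 4-methoxybenzoate | COc1ccc(C(=O)O[C@H]2/C=C(\C)CC/C=C(\C)CCCC2(C)C)cc1 | intermediate
22 | (1S,2E,6R,7R)-6,7-epoxy-3,7,11,11-tetramethylcycloundec-2-en-1-yl 4-methoxybenzoate | COc1ccc(C(=O)O[C@H]2/C=C(\C)CC[C@H]3O[C@]3(C)CCCC2(C)C)cc1 | target

**Totals**
Total step count: 11. Longest linear sequence: 8 steps (steps 1, 2, 3, 4, 8, 9, 10, 11).

**Steps most likely to fail**

1. Step 10. What may go wrong: intermolecular coupling to oligomers outrunning closure of the strained ring; protodeboronation or β-hydride elimination of the alkyl group on palladium; slow ionisation of the allylic ester by zerovalent palladium.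
Fallback (sets out from 19, comes back at 21): 19 would be hydroborated as in step 10 to borane 20, but then oxidised (NaBO3·4H2O, THF/H2O) to the primary alcohol (3E,5S,10E)-1-hydroxy-11-iodo-3,6,6,10-tetramethylundeca-3,10-dien-5-yl 4-methoxybenzoate F1. Dess–Martin periodinane (NaHCO3, CH2Cl2, 0 °C) would give the β,γ-unsaturated aldehyde (3E,5S,10E)-11-iodo-3,6,6,10-tetramethyl-1-oxoundeca-3,10-dien-5-yl 4-methoxybenzoate F2, used without storage. A Nozaki–Hiyama–Kishi macrocyclisation (CrCl2 in excess, NiCl2 1 mol%, DMSO/THF, 2 mM, rt) would then form the same C5–C6 bond by addition of the alkenylchromium species to the aldehyde, giving the ring allylic alcohol (1S,2E,6E)-5-hydroxy-3,7,11,11-tetramethylcycloundeca-2,6-dien-1-yl 4-methoxybenzoate F3 as a mixture of C5 epimers that converge. Acylation (ClCO2Me, pyridine, DMAP, CH2Cl2) would give the carbonate (1S,2E,6E)-5-[(methoxycarbonyl)oxy]-3,7,11,11-tetramethylcycloundeca-2,6-dien-1-yl 4-methoxybenzoate F4. Palladium-catalysed hydride transfer (Pd(PPh3)4, NaBH4, THF, rt) would remove the extra oxygen by hydride attack at the less hindered C5 terminus of the allyl intermediate and return 21.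

2. Step 8. What may go wrong: erosion of enantioselectivity by an uncatalysed background addition promoted by residual lithium salts, or sluggish catalysed addition to the hindered neopentyl aldehyde with competing butyl transfer.
Fallback (sets out from 9 and 14, comes back at 17): dienyllithium 15, made from 14 and t-BuLi, would be added directly to 9 (Et2O, −78 °C) to give the racemic dienol (3E,10E)-11-iodo-3,6,6,10-tetramethylundeca-1,3,10-trien-5-ol F5. Dess–Martin oxidation would give the dienone (3E,10E)-11-iodo-3,6,6,10-tetramethylundeca-1,3,10-trien-5-one F6. A Corey–Bakshi–Shibata reduction ((R)-Me-CBS oxazaborolidine, catecholborane, toluene, −78 °C) would return 17; the tert-alkyl group is expected to act as the large substituent, the sense would be confirmed by Mosher analysis, and the other catalyst enantiomer used if needed.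

3. Step 11. What may go wrong: poor facial selectivity if the face preferred by the catalyst is the one shielded by the ring conformation (mismatched pairing), and competing oxidation of the C2=C3 olefin on long reaction times.
Fallback (sets out from 21, comes back at 22): NBS in aqueous DME at 0 °C would give the bromohydrin (1S,2E,6S,7R)-6-bromo-7-hydroxy-3,7,11,11-tetramethylcycloundec-2-en-1-yl 4-methoxybenzoate F7, by bromonium formation on the more accessible face of the electron-rich C6=C7 olefin and anti opening by water at the tertiary C7. DBU in CH2Cl2 would then close the oxirane by displacement of bromide at C6 with inversion. This places oxygen on the face opposite to that of direct electrophilic attack, so an unfavourable intrinsic bias of the ring would become the route to 22.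

**Further compounds**
F1 | step 10 | (3E,5S,10E)-1-hydroxy-11-iodo-3,6,6,10-tetramethylundeca-3,10-dien-5-yl 4-methoxybenzoate | COc1ccc(cc1)C(=O)O[C@@H](/C=C(C)/CCO)C(C)(C)CCC/C(C)=C/I
F2 | step 10 | (3E,5S,10E)-11-iodo-3,6,6,10-tetramethyl-1-oxoundeca-3,10-dien-5-yl 4-methoxybenzoate | COc1ccc(cc1)C(=O)O[C@@H](/C=C(C)/CC=O)C(C)(C)CCC/C(C)=C/I
F3 | step 10 | (1S,2E,6E)-5-hydroxy-3,7,11,11-tetramethylcycloundeca-2,6-dien-1-yl 4-methoxybenzoate (C5 epimers) | COc1ccc(C(=O)O[C@H]2/C=C(\C)CC(O)/C=C(\C)CCCC2(C)C)cc1
F4 | step 10 | (1S,2E,6E)-5-[(methoxycarbonyl)oxy]-3,7,11,11-tetramethylcycloundeca-2,6-dien-1-yl 4-methoxybenzoate (C5 epimers) | COc1ccc(C(=O)O[C@H]2/C=C(\C)CC(OC(=O)OC)/C=C(\C)CCCC2(C)C)cc1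
F5 | step 8 | (3E,10E)-11-iodo-3,6,6,10-tetramethylundeca-1,3,10-trien-5-ol (racemic) | C=C/C(C)=C/C(O)C(C)(C)CCC/C(C)=C/I
F6 | step 8 | (3E,10E)-11-iodo-3,6,6,10-tetramethylundeca-1,3,10-trien-5-one | C=C/C(C)=C/C(=O)C(C)(C)CCC/C(C)=C/I
F7 | step 11 | (1S,2E,6S,7R)-6-bromo-7-hydroxy-3,7,11,11-tetramethylcycloundec-2-en-1-yl 4-methoxybenzoate | COc1ccc(C(=O)O[C@H]2/C=C(\C)CC[C@H](Br)[C@@](O)(C)CCCC2(C)C)cc1
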